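All runs are simulated on assumed constants, and the scatter is random.

Colleague, here is the quick number for ash, larch and elm. They use the same charges of partner and free catalyst as the dawn and noon runs, and their charge of starting material, c, differs.

the same everywhere: partner 0.0525 M; free catalyst 3.2 mM
- dawn: starting material 0.0098 M; run made earlier
- noon: starting material 0.039 M; run made earlier
- ash: starting material 0.012 M; time 4.0 d
- larch: starting material 0.025 M; time 4.0 d
- elm: starting material 0.050 M; time 4.0 d

| run | time / d | product / % |
|---|---|---|
| dawn | 0.833 | 26 |
| dawn | 1.67 | 45 |
| dawn | 2.50 | 58 |
| dawn | 3.00 | 65 |
| dawn | 4.00 | 68 |
| noon | 0.333 | 4 |
| noon | 0.625 | 14 |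
| noon | 1.04 | 17 |
| noon | 2.00 | 32 |
| noon | 4.00 | 39 |

(standard deviation of a reading: 1.5 percentage points)

- a reading or a percentage of product counts all its forms, free or not
- the concentration of product that is asked is that of its free form alone
- "hardly changes" means that all values lie within two and a half points (for a concentration: within two and a half percent of the largest)

- [product] (only what is free in solution) at the end for ash, larch, elm, in this order
- how that number moves from the first to the last of them (falls all the way / hardly changes / rises, then falls / rises all the way / falls, then rises)

1. We look for the order of final product in c. Noon's c is 3.98 times dawn's, and the last readings give 0.00666 M of product for dawn and 0.0152 M for noon.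

2. So n = 0.597 is the apparent order, the slope of the logarithm of final product against the logarithm of c. This is a reading and carries the scatter. With n below one, and with partner and free catalyst held, a larger c gives more total product but a lower percentage.

3. Scaling from dawn, we reckon total product of 0.00752 M, 0.0117 M and 0.0176 M. Elm lies beyond noon's charge, so its figure is an extrapolation. These totals count every form of product, free or not, as the readings do.

4. Your hunch, the forecast, is a different number, for free product: 0.0063 M, 0.0108 M, 0.0152 M, so rises all the way. Its ground: “The stall comes at a similar time, not at a similar product level”.

The flasks give 0.00742 M, 0.00975 M and 0.00851 M of free product, so the row rises, then falls, turning at a charge of starting material of 0.028 M. The two part between larch and elm, where the forecast rises and the flasks fall.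

    starting material + free catalyst → catalyst intermediate A (k = 0.140 /M/min)
    catalyst intermediate A → catalyst intermediate B (k = 0.0110 /min)
    partner + catalyst intermediate B → catalyst intermediate C (k = 0.220 /M/min)
    catalyst intermediate C → free catalyst + product (k = 0.0110 /min)
    partner → decomposed reagent (k = 5.50 × 10⁻⁴ /min)
    starting material + product ⇌ idle adduct, settled at all times (K = 36.0 /M)

Elm's total product, free and bound in idle adduct, is 0.0158 M against ash's 0.00797 M, an order of 0.480, which is below one like our n of 0.597. Larch, the second flask, holds 0.0123 M against our 0.0117 M. One reason for the turn is the conversion of partner, the limiting reagent, into decomposed reagent: elm keeps 0.342% of its partner charge at 4.00 d, with 0.0365 M of decomposed reagent formed. Taking that conversion away turns the shape and lifts elm's free product from 0.00851 M to 0.0212 M.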